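**Retrosynthetic overview**
- The two prenyl groups come from allyl groups by olefin cross-metathesis; the allyl groups come from a double aromatic Claisen rearrangement of the bis-O-allyl ether of cotoin (2,6-dihydroxy-4-methoxybenzophenone).
- The phloroglucinol ring of cotoin comes from 6-phenacyl-4-methoxy-2-pyranone by methoxide ring opening and intramolecular (Dieckmann-type) Claisen cyclisation.
- The key C–C bond, the later aryl–C(=O) bond, is made as CH2–C(=O)Ph by an intermolecular crossed Claisen condensation of lithiated 4-methoxy-6-methyl-2-pyranone with methyl benzoate.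
- Ring order: the pyranone ring is bought (triacetic acid lactone) and the phenyl ring comes intact with methyl benzoate; the only ring formed is the benzenoid ring, made from the pyranone carbons in step 3.

Assumption: the target has no stereocentre and no stereogenic double bond, so it is one achiral compound and no stereocontrol is needed.

**Route**

Step 1
Reactants: 1 4-hydroxy-6-methyl-2H-pyran-2-one (triacetic acid lactone)
Product: 2 4-methoxy-6-methyl-2H-pyran-2-one
Conditions: Me2SO4 (1.2 equiv), K2CO3 (1.5 equiv), acetone, reflux
Reagents that add atoms: dimethyl sulfate, COS(=O)(=O)OC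
Why: Williamson-type O-methylation of the acidic vinylogous acid gives mainly the 4-methoxy-2-pyranone (the minor 2-methoxy-4-pyranone isomer is removed by crystallisation); no stereocentre is involved.

Step 2
Reactants: 2 4-methoxy-6-methyl-2H-pyran-2-one; 3 methyl benzoate
Product: 5 4-methoxy-6-(2-oxo-2-phenylethyl)-2H-pyran-2-one, via lithiated pyrone 4 (not isolated)
Conditions: LiHMDS (2.2 equiv), THF, −78 °C; then 3, −78 → 0 °C; aq. HCl
Reagents that add atoms: none
Why: Crossed Claisen condensation in which the dienolate of the vinylogous C6-methyl group attacks the non-enolisable ester through its exocyclic carbon and the second equivalent of base traps the more acidic β-keto product as its enolate, which drives the reaction and prevents over-acylation; no stereocentre is formed.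

Step 3
Reactants: 5 4-methoxy-6-(2-oxo-2-phenylethyl)-2H-pyran-2-one
Product: 7 (2,6-dihydroxy-4-methoxyphenyl)(phenyl)methanone (cotoin), via ring-opened keto ester 6 (not isolated)
Conditions: NaOMe (3 equiv), dry MeOH, reflux; aq. HCl
Reagents that add atoms: none
Why: Methoxide opens the lactone to the (E)-β-methoxy enoate, whose ester stays cis to the diketone chain, and the 1,3-diketone carbanion closes onto that ester in a Dieckmann-type intramolecular Claisen condensation followed by irreversible aromatising tautomerisation, while methoxide in methanol makes exchange at the enol ether degenerate so the 4-OMe is kept; no stereocentre.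

Step 4
Reactants: 7 (2,6-dihydroxy-4-methoxyphenyl)(phenyl)methanone
Product: 9 [4-methoxy-2,6-bis(prop-2-en-1-yloxy)phenyl](phenyl)methanone, via mono-allyl ether 8 (not isolated)
Conditions: allyl bromide (3 equiv), K2CO3 (4 equiv), DMF, 60 °C
Reagents that add atoms: allyl bromide, C=CCBr
Why: Williamson ether synthesis in a polar aprotic solvent favours O- over C-allylation, and the twisted benzoyl group chelates the ortho-OH only weakly, so both phenols are alkylated; no stereocentre.

Step 5
Reactants: 9 [4-methoxy-2,6-bis(prop-2-en-1-yloxy)phenyl](phenyl)methanone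
Product: 11 [2,6-dihydroxy-4-methoxy-3,5-di(prop-2-en-1-yl)phenyl](phenyl)methanone, via mono-rearranged phenol 10 (not isolated)
Conditions: PhNEt2, 200 °C, sealed tube, Ar
Reagents that add atoms: none
Why: Two successive aromatic Claisen [3,3]-sigmatropic rearrangements each deliver an allyl group to the only hydrogen-bearing ortho carbon (C3, then C5), and tautomerisation restores the phenol; no stereocentre.

Step 6
Reactants: 11 [2,6-dihydroxy-4-methoxy-3,5-di(prop-2-en-1-yl)phenyl](phenyl)methanone
Product: 13 [2,6-dihydroxy-4-methoxy-3,5-bis(3-methylbut-2-en-1-yl)phenyl](phenyl)methanone, via mono-prenyl phenol 12 (not isolated)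
Conditions: Grubbs II (10 mol %), 2-methylbut-2-ene/CH2Cl2 1:1, 40 °C, sealed tube
Reagents that add atoms: 2-methylbut-2-ene, CC=C(C)C
Why: Olefin cross-metathesis of the terminal allyl groups with a large excess of 2-methylbut-2-ene converts each into a prenyl group, free phenols and the diaryl ketone being tolerated by the ruthenium carbene; the new alkenes carry a gem-dimethyl terminus, so no E/Z or stereocentre question arises.

**Compound list**
1 | 4-hydroxy-6-methyl-2H-pyran-2-one (triacetic acid lactone) | CC1=CC(O)=CC(=O)O1 | starting material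
2 | 4-methoxy-6-methyl-2H-pyran-2-one | COC1=CC(=O)OC(C)=C1 | intermediate
3 | methyl benzoate | COC(=O)c1ccccc1 | starting material
4 | [(4-methoxy-2-oxo-2H-pyran-6-yl)methyl]lithium (lithium dienolate of 2) | [Li]CC1=CC(OC)=CC(=O)O1 | intermediate
5 | 4-methoxy-6-(2-oxo-2-phenylethyl)-2H-pyran-2-one | COC1=CC(=O)OC(CC(=O)c2ccccc2)=C1 | intermediate
6 | methyl (2E)-3-methoxy-5,7-dioxo-7-phenylhept-2-enoate | COC(=O)/C=C(/OC)CC(=O)CC(=O)c1ccccc1 | intermediate
7 | (2,6-dihydroxy-4-methoxyphenyl)(phenyl)methanone (cotoin) | COc1cc(O)c(C(=O)c2ccccc2)c(O)c1 | intermediate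
8 | [2-hydroxy-4-methoxy-6-(prop-2-en-1-yloxy)phenyl](phenyl)methanone | COc1cc(O)c(C(=O)c2ccccc2)c(OCC=C)c1 | intermediate
9 | [4-methoxy-2,6-bis(prop-2-en-1-yloxy)phenyl](phenyl)methanone | COc1cc(OCC=C)c(C(=O)c2ccccc2)c(OCC=C)c1 | intermediate
10 | [2-hydroxy-4-methoxy-3-(prop-2-en-1-yl)-6-(prop-2-en-1-yloxy)phenyl](phenyl)methanone | COc1cc(OCC=C)c(C(=O)c2ccccc2)c(O)c1CC=C | intermediate
11 | [2,6-dihydroxy-4-methoxy-3,5-di(prop-2-en-1-yl)phenyl](phenyl)methanone | COc1c(CC=C)c(O)c(C(=O)c2ccccc2)c(O)c1CC=C | intermediate
12 | [2,6-dihydroxy-4-methoxy-3-(3-methylbut-2-en-1-yl)-5-(prop-2-en-1-yl)phenyl](phenyl)methanone | COc1c(CC=C)c(O)c(C(=O)c2ccccc2)c(O)c1CC=C(C)C | intermediate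
13 | [2,6-dihydroxy-4-methoxy-3,5-bis(3-methylbut-2-en-1-yl)phenyl](phenyl)methanone | COc1c(CC=C(C)C)c(O)c(C(=O)c2ccccc2)c(O)c1CC=C(C)C | target

**Summary**
Total step count: 6. Longest linear sequence: 6 steps (1 → 13); methyl benzoate 3 enters at step 2.

**Steps most likely to fail, with fallbacks**

Step 2 (crossed Claisen condensation). The risks are sluggish acylation by the ester, self-condensation of the pyrone anion, or attack at C3. The fallback sets out from 2 and comes back at 5. The same lithium dienolate (LiHMDS, THF, −78 °C) is added to benzaldehyde in an intermolecular aldol reaction and quenched cold with AcOH to give racemic 6-(2-hydroxy-2-phenylethyl)-4-methoxy-2H-pyran-2-one F1. Its carbinol is then oxidised with Dess–Martin periodinane in CH2Cl2, which removes the stereocentre and gives 5.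

Step 3 (pyranone-to-phloroglucinol ring transformation). The risks are the competing aldol-mode closure to a biphenyl resorcylate or retro-Claisen loss of the benzoyl group. The fallback sets out from methyl benzoate 3 and comes back at 7, using an open-chain polyketide instead of the pyranone. Crossed Claisen condensation of 3 with the dianion of pentane-2,4-dione (NaH, DME, reflux) gives 1-phenylhexane-1,3,5-trione F2. Its trianion (LDA, 3.3 equiv, THF, 0 °C) is carboxylated at the terminal methyl with CO2 to give 3,5,7-trioxo-7-phenylheptanoic acid F3. This is esterified cold with TMSCHN2 (MeOH/toluene) to methyl 3,5,7-trioxo-7-phenylheptanoate F4. KOH in methanol then effects the Claisen-type cyclisation of this ester to (2,4,6-trihydroxyphenyl)(phenyl)methanone F5. Finally, the most acidic 4-OH is methylated selectively with Me2SO4 (1.0 equiv)/K2CO3 in acetone at room temperature to give 7.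

Step 5 (double thermal Claisen rearrangement). The risks are incomplete second rearrangement or cyclisation of the o-allylphenols to dihydrobenzofurans at 200 °C. The fallback sets out from 7 and comes back at 11, replacing the O-allylation/rearrangement pair by halogenation and cross-coupling. NBS (2.05 equiv, MeCN, 0 °C) brominates the only two free ring positions to give (3,5-dibromo-2,6-dihydroxy-4-methoxyphenyl)(phenyl)methanone F6. Twofold Stille coupling with allyltributylstannane (Pd(PPh3)4, DMF, 100 °C) then gives 11.

**Further compounds**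
F1 | step 2 | 6-(2-hydroxy-2-phenylethyl)-4-methoxy-2H-pyran-2-one (racemic) | COC1=CC(=O)OC(CC(O)c2ccccc2)=C1
F2 | step 3 | 1-phenylhexane-1,3,5-trione | CC(=O)CC(=O)CC(=O)c1ccccc1
F3 | step 3 | 3,5,7-trioxo-7-phenylheptanoic acid | OC(=O)CC(=O)CC(=O)CC(=O)c1ccccc1
F4 | step 3 | methyl 3,5,7-trioxo-7-phenylheptanoate | COC(=O)CC(=O)CC(=O)CC(=O)c1ccccc1
F5 | step 3 | (2,4,6-trihydroxyphenyl)(phenyl)methanone | Oc1cc(O)c(C(=O)c2ccccc2)c(O)c1
F6 | step 5 | (3,5-dibromo-2,6-dihydroxy-4-methoxyphenyl)(phenyl)methanone | COc1c(Br)c(O)c(C(=O)c2ccccc2)c(O)c1Br
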